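The ratio of enzyme between the gamma and alpha runs was 2.06, but the ratio of their substrate decay constants, as read, was 1.40, which is less than the enzyme ratio and near its square root, 1.43.

common to all: substrate 0.10 M
- alpha: enzyme 18 µM; run made earlier
- gamma: enzyme 37 µM; run made earlier
- north-east: enzyme 14 µM; time 4.0 d
- west: enzyme 30 µM; time 15 d

- alpha (time / h: target / %, substrate / %): 4.00: 36.5, 58.1; 8.00: 48.4, 38.2; 20.0: 49.0, 11.2; 50.0: 38.1, 0.2
- gamma (time / h: target / %, substrate / %): 12.0: 58.3, 15.9; 25.0: 48.2, 1.7; 40.0: 39.6, 0; 50.0: 37.2, 0

(readings scatter by 1 percentage point)

- the winner by amount of target, in percent of the substrate charged; "neither" if no more than 2 percentage points parts them (north-east / west / neither)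
- how much target is there at the end, in percent of the substrate charged: north-east
- how much target is there at the end, in percent of the substrate charged: west

- candidate steps: 2 enzyme <-> resting dimer; substrate + enzyme -> target + enzyme; target <-> isomer of the product

I read that square root as free enzyme in balance with resting dimer at every moment. That balance was the top rung of my ladder, and it gave me the enzyme dependence of the next one. Substrate loss looked pseudo-first-order, so I scaled the alpha constant by the square root:

alpha: 0.109 h⁻¹
north-east: 0.0965 h⁻¹, half-life 7.18 h
west: 0.141 h⁻¹, half-life 4.90 h

The next rung was the fall of target in gamma, where substrate read 1.7% at 25.0 h and 0% at 40.0 h. I took the two slopes, as fractions of the charge, and from them the relaxation: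

slopes: 0.00573 h⁻¹, then 0.00240 h⁻¹
relaxation: 0.0697 h⁻¹, half-life 9.95 h
plateau: 34.8%

This last value is my plateau share: the part of the charge that stays target once target and isomer of the product balance. At 50.0 h, alpha read 38.1% and gamma 37.2%, against a scatter of 1 percentage point, so I took the plateau as independent of enzyme.

The slowest rung was the relaxation, slower than substrate loss in either flask. Still, north-east's 96 h held 9.65 relaxation half-lives, and west's 360 h held 36.2. I expected both flasks on the plateau.

The forecast gave neither, with 35.3% for north-east and 35% for west, and held that “isomerisation appears independent of enzyme”.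

The flasks gave neither: north-east 35.8%, west 35.7%, against my plateau share of 34.8%.

    2 enzyme ⇌ resting dimer, settled at all times (K = 50000 M⁻¹)
    substrate + enzyme → target + enzyme, rate k2*[substrate]*[enzyme]/(1 + ([substrate]/Km2) + ([target]/Kp2)) (0.270 M, 25.0 mM, k = 31000 M⁻¹ h⁻¹)
    target ⇌ isomer of the product (K = 1.80, k = 0.0570 h⁻¹)

The neighbour flask was west with a quarter of the substrate, 0.025 M. The plateau is a share of the charge, so I carried over 34.8% unchanged. After 15.0 d, that flask had 0% of its substrate left and stood at 35.7% target.

(All runs are simulated with made-up constants; noise was put on by code.)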